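**Retrosynthetic overview**

- Target (2R)-flavanone 22 comes from 20 by removal of the C5 O-methyl and the ring B methoxymethyl group. Ring C of 20 is closed at O1–C2 by Mitsunobu inversion of the (S)-carbinol 19 through the C8a hydroxyl.
- The strategy rests on ring A: carbons C4a, C5, C6, C7, C8 and C8a carry oxygen on C5, C7 and C8a and the acyl carbon C4 on C4a. This is a folded poly-β-keto chain, so C4a–C8a is cut as a Claisen condensation of the open-chain ester 16.
- Ester 16 comes from 4-methoxy-3-prenyl-2-pyrone 14, which supplies chain C3 to C7 with O5 already methylated and prenyl on C4, plus the enolate of methyl acetate (C1, C2).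
- Pyrone 14 comes from lateral aldol of pyrone 9 (from triacetic acid lactone) with ring B aldehyde 5 (from 3,5-dibromo-4-hydroxybenzaldehyde), then oxidation, asymmetric transfer hydrogenation and silylation.
- Ring order: ring B is bought, ring A is formed in step 10, ring C in step 12.

Key step: step 10

**Remarks on the chemistry**

- The stereocentre in the given SMILES is R at C2 (O1 > C1' > C3 > H); the route is built for that enantiomer.
- Prenyl = 3-methylbut-2-enyl. Ar = 4-(methoxymethoxy)-3,5-diprenylphenyl. Ring positions use flavanone numbering. Ester 16 uses chain numbering C1–C9, where C1 becomes C8a, C6 becomes C4a, C7 becomes C4 and C9 becomes C2.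
- Ester 16 is drawn as the open-chain triketone tautomer. Its enol and 2-hydroxy-2H-pyran (ring-chain) tautomers should interconvert under the basic conditions of step 10, so 16 is carried on crude.

**Route**

Step 1
Reactants: 1 3,5-dibromo-4-hydroxybenzaldehyde
Product: 2 3,5-dibromo-4-(methoxymethoxy)benzaldehyde
Conditions: MOMCl, K2CO3, acetone, 0 °C to rt
Reagents that add atoms: chloromethyl methyl ether, COCCl
Why: O-alkylation of the acidic 2,6-dibromophenoxide (Williamson-type methoxymethylation) gives an acetal that should survive the organolithium, transfer-hydrogenation and Mg(OMe)2 steps and is removed last.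

Step 2
Reactants: 2 3,5-dibromo-4-(methoxymethoxy)benzaldehyde; 3 tributyl(3-methylbut-2-enyl)stannane
Product: 5 4-(methoxymethoxy)-3,5-diprenylbenzaldehyde, via monoprenylated bromide 4 (not isolated)
Conditions: 3 (excess), Pd(PPh3)4 (zerovalent palladium, cat.), DMF, 100 °C
Reagents that add atoms: 3 tributyl(3-methylbut-2-enyl)stannane, CCCC[Sn](CCCC)(CCCC)CC=C(C)C
Why: Twofold Stille coupling, in which oxidative addition into the electron-poor aryl bromides, prenyl transfer from tin and reductive elimination at the unsubstituted allyl terminus should give the linear prenyl arene.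

Step 3
Reactants: 6 4-hydroxy-6-methyl-2H-pyran-2-one (triacetic acid lactone); 7 3-methylbut-2-enyl acetate
Product: 8 4-hydroxy-6-methyl-3-prenyl-2H-pyran-2-one
Conditions: 7, Pd(PPh3)4 (zerovalent palladium, cat.), DBU, toluene, 80 °C
Reagents that add atoms: 7 3-methylbut-2-enyl acetate, CC(C)=CCOC(C)=O
Why: Tsuji–Trost allylation, in which the soft pyronate carbon C3 attacks the prenyl π-allyl palladium complex at its less hindered CH2 terminus, while any O-allyl ether re-ionises under the catalyst so that the C3-prenyl product accumulates.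

Step 4
Reactants: 8 4-hydroxy-6-methyl-3-prenyl-2H-pyran-2-one
Product: 9 4-methoxy-6-methyl-3-prenyl-2H-pyran-2-one
Conditions: Me2SO4, K2CO3, acetone, reflux
Reagents that add atoms: dimethyl sulfate, COS(=O)(=O)OC
Why: O-methylation of the vinylogous acid with a hard electrophile gives the 4-methoxy-2-pyrone (vinylogous ester), the usual outcome for 4-hydroxy-2-pyrones under these conditions.

Step 5
Reactants: 9 4-methoxy-6-methyl-3-prenyl-2H-pyran-2-one; 5 4-(methoxymethoxy)-3,5-diprenylbenzaldehyde
Product: 11 racemic 6-(2-Ar-2-hydroxyethyl)-4-methoxy-3-prenyl-2H-pyran-2-one, via 6-lithiomethyl pyrone 10 (not isolated)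
Conditions: LiN(i-Pr)2, THF, −78 °C; then 5, −78 °C; aq. NH4Cl
Reagents that add atoms: none
Why: Lateral (vinylogous) lithiation of the 6-methyl group, the only acidic site once C3 is blocked, followed by aldol addition to the aldehyde; the carbinol forms racemic and is corrected in steps 6 and 7.

Step 6
Reactants: 11 racemic 6-(2-Ar-2-hydroxyethyl)-4-methoxy-3-prenyl-2H-pyran-2-one
Product: 12 6-(2-Ar-2-oxoethyl)-4-methoxy-3-prenyl-2H-pyran-2-one
Conditions: Dess–Martin periodinane, CH2Cl2, 0 °C to rt; aq. NaHCO3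
Reagents that add atoms: none
Why: Dess–Martin oxidation of the secondary benzylic alcohol under near-neutral conditions removes the racemic centre without touching the alkenes, the acetal or the pyrone.

Step 7
Reactants: 12 6-(2-Ar-2-oxoethyl)-4-methoxy-3-prenyl-2H-pyran-2-one
Product: 13 6-[(2S)-2-Ar-2-hydroxyethyl]-4-methoxy-3-prenyl-2H-pyran-2-one
Conditions: RuCl[(S,S)-TsDPEN](p-cymene) (divalent ruthenium, cat.), HCO2H/Et3N (5:2), CH2Cl2, rt
Reagents that add atoms: none
Why: Noyori asymmetric transfer hydrogenation, in which the Ru–H/N–H catalyst delivers hydride to the aryl ketone with the aryl group stacked on the η6-arene, so that by analogy with acetophenone the (S,S)-ligand should give the (S)-carbinol (to be confirmed by Mosher ester analysis) while trisubstituted alkenes and the pyrone stay inert.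

Step 8
Reactants: 13 6-[(2S)-2-Ar-2-hydroxyethyl]-4-methoxy-3-prenyl-2H-pyran-2-one
Product: 14 6-[(2S)-2-Ar-2-(tert-butyldimethylsilyloxy)ethyl]-4-methoxy-3-prenyl-2H-pyran-2-one
Conditions: TBSCl, imidazole, DMF, rt
Reagents that add atoms: tert-butyldimethylsilyl chloride, CC(C)(C)[Si](C)(C)Cl
Why: Silylation masks the hydroxyl, which after ring opening would otherwise add to C5 of the vinylogous ester, and the silyl ether is removable later with fluoride.

Step 9
Reactants: 14 6-[(2S)-2-Ar-2-(tert-butyldimethylsilyloxy)ethyl]-4-methoxy-3-prenyl-2H-pyran-2-one; 15 methyl acetate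
Product: 16 methyl (4E,9S)-9-Ar-9-(tert-butyldimethylsilyloxy)-5-methoxy-3,7-dioxo-4-prenylnon-4-enoate
Conditions: 15, LiN(i-Pr)2 (excess), THF, −78 °C; then 14, −78 to −40 °C; aq. NH4Cl (about pH 7) at −78 °C; used crude
Reagents that add atoms: 15 methyl acetate, COC(C)=O
Why: Crossed Claisen acylation of an ester enolate by an enol lactone, in which the enolate adds to the pyrone C2 carbonyl, the tetrahedral intermediate expels the ring enolate (O1–C6) to open the ring, excess enolate absorbs the acidic β-keto ester proton, the C3 prenyl group hinders conjugate attack at C4, and the cis relation of chain C3 and C6 across the enol ether is inherited from the ring.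

Step 10
Reactants: 16 methyl (4E,9S)-9-Ar-9-(tert-butyldimethylsilyloxy)-5-methoxy-3,7-dioxo-4-prenylnon-4-enoate
Product: 18 (3S)-3-Ar-3-(tert-butyldimethylsilyloxy)-1-(4,6-dihydroxy-2-methoxy-3-prenylphenyl)propan-1-one, via cyclohexenedione Claisen adduct 17 (not isolated)
Conditions: Mg(OMe)2, MeOH, 50 °C to reflux; AcOH, 0 °C
Reagents that add atoms: none
Why: Mg(OMe)2 removes a C6 proton of 16 (flanked by the C7 ketone and the C5=C4–C3=O vinylogous carbonyl) to give a magnesium dienolate whose C6 carbon (future C4a) attacks the magnesium-bound C1 ester carbonyl (future C8a); loss of methoxide gives cyclohexenedione 17, which enolises to the aromatic ring. The closest known reaction is the Mg(OMe)2 Claisen cyclisation of 3,5,7-triketo esters and of their pyrone-derived enol ether forms to acylphloroglucinols. Ring A closes in the 6-exo-trig mode at the ester carbonyl. No stereocentre is formed, and C9 is not epimerisable; the only threat to it is loss of silanolate across C8–C9, which should be slow because the C7 carbonyl sits in the dienolate and does not acidify C8. The step needs Claisen closure (C6 onto C1) over aldol closure (C2 onto C7) and over O-cyclisation: the (4E) enol ether holds C3 and C6 cis so that C1 reaches C6, the C7 carbonyl is tied up as the magnesium enolate and is a poor aldol acceptor, and the methylated O5 cannot close a pyranone. Because O5 enters methylated, ring A emerges with only the C7 and C8a hydroxyls free and prenyl fixed at C6.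

Step 11
Reactants: 18 (3S)-3-Ar-3-(tert-butyldimethylsilyloxy)-1-(4,6-dihydroxy-2-methoxy-3-prenylphenyl)propan-1-one
Product: 19 (3S)-3-Ar-3-hydroxy-1-(4,6-dihydroxy-2-methoxy-3-prenylphenyl)propan-1-one
Conditions: HF·pyridine, pyridine, THF, 0 °C to rt
Reagents that add atoms: none
Why: Fluoride-driven Si–O cleavage under pyridine-buffered conditions should free the carbinol without base-induced dehydration of the β-hydroxy ketone and without loss of the methoxymethyl acetal.

Step 12
Reactants: 19 (3S)-3-Ar-3-hydroxy-1-(4,6-dihydroxy-2-methoxy-3-prenylphenyl)propan-1-one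
Product: 20 (2R)-2-Ar-7-hydroxy-5-methoxy-6-prenyl-2,3-dihydro-4H-chromen-4-one
Conditions: PPh3, DIAD, THF (high dilution), 0 °C to rt
Reagents that add atoms: none
Why: Intramolecular Mitsunobu etherification, in which the C8a phenol, the only hydroxyl that can reach the activated carbinol (6-exo-tet), displaces the alkoxyphosphonium with inversion, turning the (S)-carbinol into (R)-C2, while dilution suppresses intermolecular attack by the C7 hydroxyl.

Step 13
Reactants: 20 (2R)-2-Ar-7-hydroxy-5-methoxy-6-prenyl-2,3-dihydro-4H-chromen-4-one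
Product: 21 (2R)-2-Ar-5,7-dihydroxy-6-prenyl-2,3-dihydro-4H-chromen-4-one
Conditions: MgI2, THF, 50 °C; aq. NH4Cl
Reagents that add atoms: none
Why: Chelation-controlled demethylation, in which magnesium binds the C4 carbonyl and O5 and iodide removes the methyl group by SN2 attack, leaving the prenyl groups and the stereocentre untouched.

Step 14
Reactants: 21 (2R)-2-Ar-5,7-dihydroxy-6-prenyl-2,3-dihydro-4H-chromen-4-one
Product: 22 (2R)-5,7-dihydroxy-2-(4-hydroxy-3,5-diprenylphenyl)-6-prenyl-2,3-dihydro-4H-chromen-4-one (CNP0268011.1)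
Conditions: HCl (1 M aq.), MeOH, rt, stopped as soon as 21 is consumed
Reagents that add atoms: none
Why: Mild acid-catalysed acetal exchange with methanol removes the aryl methoxymethyl ether at room temperature, where prenyl-to-chroman cyclisation and flavanone ring opening should be slow.

**Compound list**

1 | 3,5-dibromo-4-hydroxybenzaldehyde | O=Cc1cc(Br)c(O)c(Br)c1 | starting material
2 | 3,5-dibromo-4-(methoxymethoxy)benzaldehyde | COCOc1c(Br)cc(C=O)cc1Br | intermediate
3 | tributyl(3-methylbut-2-enyl)stannane | CCCC[Sn](CCCC)(CCCC)CC=C(C)C | starting material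
4 | 3-bromo-4-(methoxymethoxy)-5-prenylbenzaldehyde (formed in the flask) | COCOc1c(Br)cc(C=O)cc1CC=C(C)C | intermediate
5 | 4-(methoxymethoxy)-3,5-diprenylbenzaldehyde | COCOc1c(CC=C(C)C)cc(C=O)cc1CC=C(C)C | intermediate
6 | 4-hydroxy-6-methyl-2H-pyran-2-one | Cc1cc(O)cc(=O)o1 | starting material
7 | 3-methylbut-2-enyl acetate | CC(C)=CCOC(C)=O | starting material
8 | 4-hydroxy-6-methyl-3-prenyl-2H-pyran-2-one | Cc1cc(O)c(CC=C(C)C)c(=O)o1 | intermediate
9 | 4-methoxy-6-methyl-3-prenyl-2H-pyran-2-one | COc1cc(C)oc(=O)c1CC=C(C)C | intermediate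
10 | 6-(lithiomethyl)-4-methoxy-3-prenyl-2H-pyran-2-one (formed in the flask) | [Li]Cc1cc(OC)c(CC=C(C)C)c(=O)o1 | intermediate
11 | racemic 6-(2-Ar-2-hydroxyethyl)-4-methoxy-3-prenyl-2H-pyran-2-one | COCOc1c(CC=C(C)C)cc(C(O)Cc2cc(OC)c(CC=C(C)C)c(=O)o2)cc1CC=C(C)C | intermediate
12 | 6-(2-Ar-2-oxoethyl)-4-methoxy-3-prenyl-2H-pyran-2-one | COCOc1c(CC=C(C)C)cc(C(=O)Cc2cc(OC)c(CC=C(C)C)c(=O)o2)cc1CC=C(C)C | intermediate
13 | 6-[(2S)-2-Ar-2-hydroxyethyl]-4-methoxy-3-prenyl-2H-pyran-2-one | CC(C)=CCc1cc([C@@H](O)Cc2cc(OC)c(CC=C(C)C)c(=O)o2)cc(CC=C(C)C)c1OCOC | intermediate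
14 | 6-[(2S)-2-Ar-2-(tert-butyldimethylsilyloxy)ethyl]-4-methoxy-3-prenyl-2H-pyran-2-one | CC(C)=CCc1cc([C@@H](O[Si](C)(C)C(C)(C)C)Cc2cc(OC)c(CC=C(C)C)c(=O)o2)cc(CC=C(C)C)c1OCOC | intermediate
15 | methyl acetate | COC(C)=O | starting material
16 | methyl (4E,9S)-9-Ar-9-(tert-butyldimethylsilyloxy)-5-methoxy-3,7-dioxo-4-prenylnon-4-enoate | CC(C)=CCc1cc([C@@H](O[Si](C)(C)C(C)(C)C)CC(=O)C/C(OC)=C(/CC=C(C)C)C(=O)CC(=O)OC)cc(CC=C(C)C)c1OCOC | intermediate
17 | 2-[(3S)-3-Ar-3-(tert-butyldimethylsilyloxy)propanoyl]-3-methoxy-4-prenylcyclohex-3-ene-1,5-dione (formed in the flask; ring CH centre undefined, enolises at once) | CC(C)=CCc1cc([C@@H](O[Si](C)(C)C(C)(C)C)CC(=O)C2C(=O)CC(=O)C(CC=C(C)C)=C2OC)cc(CC=C(C)C)c1OCOC | intermediate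
18 | (3S)-3-Ar-3-(tert-butyldimethylsilyloxy)-1-(4,6-dihydroxy-2-methoxy-3-prenylphenyl)propan-1-one | CC(C)=CCc1cc([C@@H](O[Si](C)(C)C(C)(C)C)CC(=O)c2c(O)cc(O)c(CC=C(C)C)c2OC)cc(CC=C(C)C)c1OCOC | intermediate
19 | (3S)-3-Ar-3-hydroxy-1-(4,6-dihydroxy-2-methoxy-3-prenylphenyl)propan-1-one | CC(C)=CCc1cc([C@@H](O)CC(=O)c2c(O)cc(O)c(CC=C(C)C)c2OC)cc(CC=C(C)C)c1OCOC | intermediate
20 | (2R)-2-Ar-7-hydroxy-5-methoxy-6-prenyl-2,3-dihydro-4H-chromen-4-one | CC(C)=CCc1cc([C@H]2CC(=O)c3c(cc(O)c(CC=C(C)C)c3OC)O2)cc(CC=C(C)C)c1OCOC | intermediate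
21 | (2R)-2-Ar-5,7-dihydroxy-6-prenyl-2,3-dihydro-4H-chromen-4-one | CC(C)=CCc1cc([C@H]2CC(=O)c3c(cc(O)c(CC=C(C)C)c3O)O2)cc(CC=C(C)C)c1OCOC | intermediate
22 | (2R)-5,7-dihydroxy-2-(4-hydroxy-3,5-diprenylphenyl)-6-prenyl-2,3-dihydro-4H-chromen-4-one | CC(C)=CCc1cc([C@H]2CC(=O)c3c(cc(O)c(CC=C(C)C)c3O)O2)cc(CC=C(C)C)c1O | target

**Step count**

Total: 14 steps. Longest linear sequence: 12 steps (steps 3 to 14; the ring B branch, steps 1, 2 and 5 to 14, is equally long).

**Three steps most likely to fail**

Step 9. The enolate may add in conjugate fashion at C4 with loss of methoxide, or deprotonate the lateral CH2 and trigger loss of silanolate to a styrylpyrone, instead of adding to the lactone carbonyl. The fallback sets out from 14 and comes back at 16. The pyrone carbonyl is first opened with the hard magnesium amide ClMgN(OMe)Me (from MeNHOMe·HCl and i-PrMgCl, THF, −20 °C) to the keto N-methoxy-N-methyl amide (2E,7S)-7-Ar-7-(tert-butyldimethylsilyloxy)-N,3-dimethoxy-N-methyl-5-oxo-2-prenylhept-2-enamide F1. The lithium enolate of methyl acetate is then acylated by this amide at −78 °C through its chelated tetrahedral adduct, which releases 16 on neutral work-up.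

Step 10. The chain may fold in the aldol sense (C2 onto the C7 carbonyl) to a resorcylate, or the base may cause loss of the silyloxy group from C9. The fallback abandons the chain cyclisation; it sets out from aldehyde 5 and comes back at 19.
- Commercial 2,4,6-trihydroxyacetophenone is C-prenylated (prenyl bromide, DBU, THF) to 1-(2,4,6-trihydroxy-3-prenylphenyl)ethanone F2.
- The para hydroxyl and the less hindered ortho hydroxyl are silylated (i-Pr3SiCl, imidazole, DMF) to 1-[2-hydroxy-3-prenyl-4,6-bis(triisopropylsilyloxy)phenyl]ethanone F3.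
- The remaining chelated hydroxyl next to the prenyl group is methylated (MeI, K2CO3, acetone) to 1-[2-methoxy-3-prenyl-4,6-bis(triisopropylsilyloxy)phenyl]ethanone F4.
- The diisopinocampheylboron enolate of F4 (Ipc2BCl enantiomer chosen to give the 3S adduct, Et3N, Et2O, −78 °C) adds to 5 to give (3S)-3-Ar-3-hydroxy-1-[2-methoxy-3-prenyl-4,6-bis(triisopropylsilyloxy)phenyl]propan-1-one F5.
- Bu4NF buffered with AcOH removes both aryl silyl groups and gives 19.

Step 12. The activated, electron-rich benzylic carbinol may ionise, or the β-oxyphosphonium ketone may eliminate to the chalcone and re-close; both erode the configuration at C2. The fallback sets out from 19 and comes back at 20. Compound 19 is dehydrated and cyclised without stereocontrol (NaOAc, EtOH, reflux; chalcone formation and oxa-Michael closure through the C8a hydroxyl, the only free ortho hydroxyl) to racemic 2-Ar-7-hydroxy-5-methoxy-6-prenyl-2,3-dihydro-4H-chromen-4-one F6. Kinetic resolution by asymmetric transfer hydrogenation (RuCl(TsDPEN)(p-cymene), divalent ruthenium, HCO2H/Et3N, with the ligand enantiomer that reduces the 2S ketone faster) turns the unwanted enantiomer into the cis alcohol (2S,4S)-2-Ar-5-methoxy-6-prenylchromane-4,7-diol F7. Unreacted (2R)-20 is separated from it by chromatography.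

Further compounds
F1 | step 9 | (2E,7S)-7-Ar-7-(tert-butyldimethylsilyloxy)-N,3-dimethoxy-N-methyl-5-oxo-2-prenylhept-2-enamide | CON(C)C(=O)/C(CC=C(C)C)=C(OC)\CC(=O)C[C@H](O[Si](C)(C)C(C)(C)C)c1cc(CC=C(C)C)c(OCOC)c(CC=C(C)C)c1
F2 | step 10 | 1-(2,4,6-trihydroxy-3-prenylphenyl)ethanone | CC(=O)c1c(O)cc(O)c(CC=C(C)C)c1O
F3 | step 10 | 1-[2-hydroxy-3-prenyl-4,6-bis(triisopropylsilyloxy)phenyl]ethanone | CC(=O)c1c(O[Si](C(C)C)(C(C)C)C(C)C)cc(O[Si](C(C)C)(C(C)C)C(C)C)c(CC=C(C)C)c1O
F4 | step 10 | 1-[2-methoxy-3-prenyl-4,6-bis(triisopropylsilyloxy)phenyl]ethanone | CC(=O)c1c(O[Si](C(C)C)(C(C)C)C(C)C)cc(O[Si](C(C)C)(C(C)C)C(C)C)c(CC=C(C)C)c1OC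
F5 | step 10 | (3S)-3-Ar-3-hydroxy-1-[2-methoxy-3-prenyl-4,6-bis(triisopropylsilyloxy)phenyl]propan-1-one | CC(C)=CCc1cc([C@@H](O)CC(=O)c2c(O[Si](C(C)C)(C(C)C)C(C)C)cc(O[Si](C(C)C)(C(C)C)C(C)C)c(CC=C(C)C)c2OC)cc(CC=C(C)C)c1OCOC
F6 | step 12 | racemic 2-Ar-7-hydroxy-5-methoxy-6-prenyl-2,3-dihydro-4H-chromen-4-one | CC(C)=CCc1cc(C2CC(=O)c3c(cc(O)c(CC=C(C)C)c3OC)O2)cc(CC=C(C)C)c1OCOC
F7 | step 12 | (2S,4S)-2-Ar-5-methoxy-6-prenylchromane-4,7-diol | CC(C)=CCc1cc([C@@H]2C[C@H](O)c3c(cc(O)c(CC=C(C)C)c3OC)O2)cc(CC=C(C)C)c1OCOC
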